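The cyclopentenone ring carries oxygen on C1 (ketone) and C4 (acetoxy carbinol), 1,4 across the C2=C3 double bond, with the quaternary carbinol C5 between them: the imprint of a cyclopentadiene endoperoxide opened by base. The route therefore rests on cutting both ring C–O bonds back to a C5-spiro cyclopentadiene. In one flask, singlet oxygen bridges C1 and C4 and an amine fragments the peroxide, setting the C1 ketone, the C4 carbinol and the C4 and C5 stereocentres under the influence of C6. The precursor is the diene whose O5/O6 diol is locked as an acetonide, built from methyl (S)-glycidate; acetate inversion at C4 and ketal hydrolysis finish.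

Key step: step 7

Remark on numbering: C1–C6 are the target's atoms (C1 ketone, C2=C3, C4 acetoxy carbon, C5 quaternary carbinol, C6 side-chain carbinol). In the spiro names, locant 5 is C5, locant 4 is C6, locant 6 is C1 and locant 9 is C4.

Assumption: methyl (S)-glycidate and both Grignard solutions are bought (undecylmagnesium bromide can equally be made from 1-bromoundecane and magnesium). Step 5 should give both trans-dibromides (7R,8R and 7S,8S); compound 8 is drawn as the former and both converge in step 6.

Step 1
Reactants: 1 methyl (2S)-oxirane-2-carboxylate (methyl (S)-glycidate); 2 undecylmagnesium bromide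
Product: 3 methyl (2S)-2-hydroxytetradecanoate
Conditions: 2 (1.3 equiv), CuBr·SMe2 (10 mol%), THF/Et2O, −78 → −30 °C
Reagents that add atoms: none
Why: Copper-catalysed Grignard opening of the epoxide at the unsubstituted C3 (SN2), a known entry to 2-hydroxy esters from glycidates; the C2 stereocentre is not involved, so the (S) configuration that becomes C6 is carried over unchanged.

Step 2
Reactants: 3 methyl (2S)-2-hydroxytetradecanoate; 4 allylmagnesium bromide
Product: 5 (5S)-4-(prop-2-en-1-yl)heptadec-1-ene-4,5-diol
Conditions: 4 (3.5 equiv), Et2O/THF, 0 °C → rt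
Reagents that add atoms: none
Why: Double Grignard addition to the ester; the first equivalent deprotonates the hydroxyl and the resulting magnesium alkoxide suppresses enolisation, so C6 keeps its configuration while the ester carbon becomes the future C5.

Step 3
Reactants: 5 (5S)-4-(prop-2-en-1-yl)heptadec-1-ene-4,5-diol
Product: 6 1-[(1S)-1-hydroxytridecyl]cyclopent-3-en-1-ol
Conditions: second-generation Grubbs catalyst RuCl2(=CHPh)(PCy3)(H2IMes) (2 mol%), CH2Cl2, 40 °C
Reagents that add atoms: none
Why: Ring-closing olefin metathesis of the 1,6-diene to the cyclopentene with loss of ethene, a closure that tolerates free hydroxyls; no stereocentre is touched.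

Step 4
Reactants: 6 1-[(1S)-1-hydroxytridecyl]cyclopent-3-en-1-ol
Product: 7 (4S)-4-dodecyl-2,2-dimethyl-1,3-dioxaspiro[4.4]non-7-ene
Conditions: Me2C(OMe)2, CSA (cat.), CH2Cl2, rt
Reagents that add atoms: 2,2-dimethoxypropane, COC(C)(C)OC
Why: Acid-catalysed transketalisation (acetonide formation) of the tertiary/secondary 1,2-diol; the dioxolane shields both hydroxyls from the base of step 6 and supplies the conformational lock on which step 7 depends.

Step 5
Reactants: 7 (4S)-4-dodecyl-2,2-dimethyl-1,3-dioxaspiro[4.4]non-7-ene
Product: 8 (4S,7R,8R)-7,8-dibromo-4-dodecyl-2,2-dimethyl-1,3-dioxaspiro[4.4]nonane (trans-dibromide)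
Conditions: Br2 (1.05 equiv), K2CO3, CH2Cl2, −78 °C
Reagents that add atoms: bromine, BrBr
Why: Electrophilic anti addition of bromine through a bromonium ion gives the trans-dibromide; cold, carbonate-buffered conditions keep traces of HBr from opening the ketal, and the two new stereocentres are erased again in step 6.

Step 6
Reactants: 8 (4S,7R,8R)-7,8-dibromo-4-dodecyl-2,2-dimethyl-1,3-dioxaspiro[4.4]nonane
Product: 9 (4S)-4-dodecyl-2,2-dimethyl-1,3-dioxaspiro[4.4]nona-6,8-diene
Conditions: KOtBu (3 equiv), 18-crown-6 (cat.), THF, 0 °C → rt; solution kept cold and used at once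
Reagents that add atoms: none
Why: Twofold E2 dehydrobromination: anti elimination toward a ring CH2 gives the allylic bromide and a second elimination gives the conjugated diene, which cannot tautomerise because the spiro carbon bears no hydrogen; the ketal is inert to alkoxide.

Step 7
Reactants: 9 (4S)-4-dodecyl-2,2-dimethyl-1,3-dioxaspiro[4.4]nona-6,8-diene
Product: 11 (4S,5R,9S)-4-dodecyl-9-hydroxy-2,2-dimethyl-1,3-dioxaspiro[4.4]non-7-en-6-one, via endoperoxide 10 (not isolated)
Conditions: O2, tetraphenylporphyrin (1 mol%), white LED, CH2Cl2, −78 °C; then Ar purge, Et3N (2 equiv), −78 → −20 °C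
Reagents that add atoms: dioxygen, O=O
Why: Porphyrin-sensitised singlet oxygen engages the locked s-cis diene in a suprafacial cycloaddition at C1 and C4 (with C5 fully substituted, no sigmatropic hydrogen shift can scramble the diene beforehand) to give the bicyclic endoperoxide 10; triethylamine then abstracts one bridgehead hydrogen and the O–O bond is cleaved in the same E1cB-like event, so that this carbon emerges as the C1 ketone and the other bridgehead as the C4 alkoxide. The closest known reaction type is the dye-sensitised photooxygenation of cyclopentadienes followed by amine-induced Kornblum–DeLaMare rearrangement to 4-hydroxycyclopent-2-enones. The only ring closed is the transient 2,3-dioxabicyclo[2.2.1]heptene, formed by concerted [4+2] cycloaddition and reopened in the same flask, so no ring is built net. The C4 stereocentre follows from the face of oxygen attack: the dioxolane holds C6, with its hydrogen and the first CH2 of the dodecyl chain, over one face of the diene, while the O5 face is open and is also the electronically preferred one for 5-oxygenated cyclopentadienes, so the hydroxyl should end cis to O5. The C5 stereocentre follows from which bridgehead hydrogen is taken: the dodecyl chain is cis on the dioxolane to the bridgehead that becomes C4 and shields it, so the amine should take the hydrogen on the side of C6–H, which becomes C1. The step thus needs oxygen syn to O5 and deprotonation remote from the chain, both secured by the rigid spiro-ketal (the reason a cyclic protecting group is kept), with a bulkier tertiary amine as the first variable if the site preference is modest.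

Step 8
Reactants: 11 (4S,5R,9S)-4-dodecyl-9-hydroxy-2,2-dimethyl-1,3-dioxaspiro[4.4]non-7-en-6-one
Product: 12 (4S,5S,9R)-4-dodecyl-2,2-dimethyl-6-oxo-1,3-dioxaspiro[4.4]non-7-en-9-yl acetate
Conditions: AcOH, PPh3, DIAD, THF, 0 °C → rt
Reagents that add atoms: acetic acid, CC(=O)O
Why: Mitsunobu esterification: the alkoxyphosphonium ion is displaced by acetate in an SN2 step with inversion at C4 (9S to 9R; the descriptor at C5 changes only through CIP priorities), placing the acetate trans to O5; elimination is excluded (C5 has no hydrogen, C3 is sp2), the enone disfavours ionisation, and the neutral medium leaves ketal and enone alone.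

Step 9
Reactants: 12 (4S,5S,9R)-4-dodecyl-2,2-dimethyl-6-oxo-1,3-dioxaspiro[4.4]non-7-en-9-yl acetate
Product: 13 (1R,5S)-5-hydroxy-5-[(1S)-1-hydroxytridecyl]-4-oxocyclopent-2-en-1-yl acetate (target)
Conditions: TFA/H2O (9:1), CH2Cl2, 0 °C
Reagents that add atoms: none
Why: Acid-catalysed ketal hydrolysis releases the C5/C6 diol; the secondary acetate tolerates cold aqueous acid, and since C5 is quaternary acetic acid cannot be eliminated from the 4-acetoxy enone.

Compound list
1 | methyl (2S)-oxirane-2-carboxylate | COC(=O)[C@@H]1CO1 | starting material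
2 | undecylmagnesium bromide | CCCCCCCCCCC[Mg]Br | starting material
3 | methyl (2S)-2-hydroxytetradecanoate | CCCCCCCCCCCC[C@H](O)C(=O)OC | intermediate
4 | allylmagnesium bromide | C=CC[Mg]Br | starting material
5 | (5S)-4-(prop-2-en-1-yl)heptadec-1-ene-4,5-diol | CCCCCCCCCCCC[C@H](O)C(O)(CC=C)CC=C | intermediate
6 | 1-[(1S)-1-hydroxytridecyl]cyclopent-3-en-1-ol | CCCCCCCCCCCC[C@H](O)C1(O)CC=CC1 | intermediate
7 | (4S)-4-dodecyl-2,2-dimethyl-1,3-dioxaspiro[4.4]non-7-ene | CCCCCCCCCCCC[C@@H]1OC(C)(C)OC12CC=CC2 | intermediate
8 | (4S,7R,8R)-7,8-dibromo-4-dodecyl-2,2-dimethyl-1,3-dioxaspiro[4.4]nonane, trans-dibromide (the 7S,8S isomer forms alongside) | CCCCCCCCCCCC[C@@H]1OC(C)(C)OC12C[C@@H](Br)[C@H](Br)C2 | intermediate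
9 | (4S)-4-dodecyl-2,2-dimethyl-1,3-dioxaspiro[4.4]nona-6,8-diene | CCCCCCCCCCCC[C@@H]1OC(C)(C)OC12C=CC=C2 | intermediate
10 | (5'S)-5'-dodecyl-2',2'-dimethylspiro[2,3-dioxabicyclo[2.2.1]hept-5-ene-7,4'-[1,3]dioxolane], peroxide bridge on the side of the dioxolane oxygen of the spiro carbon | CCCCCCCCCCCC[C@@H]1OC(C)(C)O[C@@]12[C@H]3C=C[C@@H]2OO3 | intermediate
11 | (4S,5R,9S)-4-dodecyl-9-hydroxy-2,2-dimethyl-1,3-dioxaspiro[4.4]non-7-en-6-one (hydroxyl cis to O5) | CCCCCCCCCCCC[C@@H]1OC(C)(C)O[C@@]12C(=O)C=C[C@@H]2O | intermediate
12 | (4S,5S,9R)-4-dodecyl-2,2-dimethyl-6-oxo-1,3-dioxaspiro[4.4]non-7-en-9-yl acetate (acetate trans to O5) | CCCCCCCCCCCC[C@@H]1OC(C)(C)O[C@@]12C(=O)C=C[C@H]2OC(C)=O | intermediate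
13 | (1R,5S)-5-hydroxy-5-[(1S)-1-hydroxytridecyl]-4-oxocyclopent-2-en-1-yl acetate | CCCCCCCCCCCC[C@H](O)[C@@]1(O)C(=O)C=C[C@H]1OC(C)=O | target

Total step count: 9.
Longest linear sequence: 9 steps, from methyl (S)-glycidate 1.

Steps most likely to fail

1. Step 7. The amine may discriminate poorly between the two bridgehead hydrogens, so that material with the wrong C5 configuration forms alongside. The strained peroxide may also rearrange thermally before it fragments. Attack of oxygen on the other face would be harmless, since plain acetylation would then replace step 8. The fallback sets out from 9 and comes back at 12. The photooxygenation is run as before to peroxide 10, which is reduced in the cold with thiourea to the cis-ene-diol (4S)-4-dodecyl-2,2-dimethyl-1,3-dioxaspiro[4.4]non-7-ene-6,9-diol F1. Dess–Martin oxidation gives (4S)-4-dodecyl-2,2-dimethyl-1,3-dioxaspiro[4.4]non-7-ene-6,9-dione F2, in which C5 is no longer stereogenic. A Corey–Bakshi–Shibata reduction ((S)-2-methyl-CBS-oxazaborolidine, catecholborane, toluene, −78 °C) then chooses between the two carbonyls under catalyst control. Hydride can enter only from the open O5 face, so the catalyst's preference for one carbinol configuration becomes a choice of carbonyl. This should give (4S,5R,9R)-4-dodecyl-9-hydroxy-2,2-dimethyl-1,3-dioxaspiro[4.4]non-7-en-6-one F3; the enantiomeric catalyst is the alternative if the pairing with C6 proves mismatched. Acetylation (Ac2O, DMAP, pyridine) leads to 12, so step 8 is bypassed as well.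

2. Step 8. Backside attack at C4 may be too slow: the carbon is neopentyl-like, and the dioxolane holds the first CH2 of the dodecyl chain close to the face that acetate must enter. The likely outcomes are recovered alcohol or retention through acyl transfer. The fallback sets out from 11 and comes back at 13. Mesylation (MsCl, Et3N, CH2Cl2, 0 °C) gives (4S,5S,9S)-4-dodecyl-2,2-dimethyl-6-oxo-1,3-dioxaspiro[4.4]non-7-en-9-yl methanesulfonate F4. The ketal is removed first (TFA/H2O, 0 °C) to give (1S,5S)-5-hydroxy-5-[(1S)-1-hydroxytridecyl]-4-oxocyclopent-2-en-1-yl methanesulfonate F5, in which the C5–C6 bond rotates freely and the chain no longer covers C4. Displacement with Bu4NOAc buffered with AcOH (acetone, rt → 40 °C) then installs the acetate with inversion and gives 13 directly.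

3. Step 6. The intermediate allylic bromide may be substituted by tert-butoxide, the second elimination may stall, or the diene may dimerise by Diels–Alder reaction during isolation. The fallback sets out from 7 and comes back at 9. Wohl–Ziegler bromination (NBS, AIBN, PhCF3, 80 °C) gives the allylic bromide (4S)-8-bromo-4-dodecyl-2,2-dimethyl-1,3-dioxaspiro[4.4]non-6-ene F6 as a diastereomer mixture. A single E2 with the non-nucleophilic amidine DBU (THF, rt) gives 9, which is passed as a cold solution into step 7 without concentration.

Further compounds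
F1 | step 7 | (4S)-4-dodecyl-2,2-dimethyl-1,3-dioxaspiro[4.4]non-7-ene-6,9-diol, both hydroxyls cis to O5 | CCCCCCCCCCCC[C@@H]1OC(C)(C)O[C@@]12[C@H](O)C=C[C@@H]2O
F2 | step 7 | (4S)-4-dodecyl-2,2-dimethyl-1,3-dioxaspiro[4.4]non-7-ene-6,9-dione | CCCCCCCCCCCC[C@@H]1OC(C)(C)OC12C(=O)C=CC2=O
F3 | step 7 | (4S,5R,9R)-4-dodecyl-9-hydroxy-2,2-dimethyl-1,3-dioxaspiro[4.4]non-7-en-6-one, hydroxyl trans to O5 | CCCCCCCCCCCC[C@@H]1OC(C)(C)O[C@@]12C(=O)C=C[C@H]2O
F4 | step 8 | (4S,5S,9S)-4-dodecyl-2,2-dimethyl-6-oxo-1,3-dioxaspiro[4.4]non-7-en-9-yl methanesulfonate | CCCCCCCCCCCC[C@@H]1OC(C)(C)O[C@@]12C(=O)C=C[C@@H]2OS(C)(=O)=O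
F5 | step 8 | (1S,5S)-5-hydroxy-5-[(1S)-1-hydroxytridecyl]-4-oxocyclopent-2-en-1-yl methanesulfonate | CCCCCCCCCCCC[C@H](O)[C@@]1(O)C(=O)C=C[C@@H]1OS(C)(=O)=O
F6 | step 6 | (4S)-8-bromo-4-dodecyl-2,2-dimethyl-1,3-dioxaspiro[4.4]non-6-ene, mixture of diastereomers at C5 and C8 | CCCCCCCCCCCC[C@@H]1OC(C)(C)OC12C=CC(Br)C2
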